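## Structural features

The target is a C30 diketone whose centre is a syn-tricyclo[4.2.1.1(2,5)]deca-3,7-diene: cyclopentene ring A (C1, C8, C7, C6, C9; C7=C8; methyl on quaternary C6) and cyclopentene ring B (C2, C3, C4, C5, C10; C3=C4; methyl on C4) are joined by the bonds C1–C2 and C5–C6. These two bonds close a boat-shaped six-membered ring C1–C2–C10–C5–C6–C9 and hold the bridges C3–C4 and C7–C8 face to face. C3 and C7 each carry the same cis-(1R,3S)-2,2-dimethyl-3-(3-oxobutyl)cyclopropyl arm, bonded through its ring carbon Ca directly to the sp2 carbon. The core has four contiguous stereocentres (C1, C2, C5, C6, all S), with tertiary C5 and quaternary C6 adjacent across the inter-ring bond, and each arm adds two adjacent centres (Ca, Cb). Fragile groups are the stacked alkenes (transannular reactions), the vinylcyclopropanes (acid), the cis-cyclopropanes and the two enolisable methyl ketones. The real difficulties are three: the like relationship of C5 and C6, which alone decides between the syn and the anti cage; the concave interior, where an inward hydrogen on C4 faces ring A and cannot be reached by a base; and two hindered alkenyl–cyclopropyl bonds that must form with retention. The key step exploits the fact that, with carbonyl groups at C3 and C7, the core is two cyclopentanones, each joined from its α-carbon to the β-carbon of the other (C6 to C5, C2 to C1), so that once C5–C6 exists the C2 enolate of the ring B ketone can close onto C1 of a ring A enone.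

## Logic of the disconnections

27 to 26. No skeletal bond is cut: the two side-chain carbonyl groups are exchanged for dioxolanes. The arms must be delivered as carbon nucleophiles, which free methyl ketones would not survive. The gain is that 26 can be assembled with organometallic chemistry. The demand is a final hydrolysis mild enough for the vinylcyclopropanes and the stacked diene.

26 to 25 and 24. The bond C3–Ca′ is cut, the link between the tetrasubstituted ring B alkene and the second arm. It joins an sp2 carbon that was a carbonyl carbon to a cyclopropyl carbon, so an enol triflate and a cyclopropylmetal are the natural partners. The cut removes eleven carbons and two stereocentres. The forward step must couple at the more hindered of the two alkenyl carbons with retention at Ca′.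

25 to 15 and 24. The bond C7–Ca is cut for the same reason, and the same reagent 24 serves a second time. Taking the two arms off one at a time lets each coupling run under its own conditions and lets material carrying a wrongly configured arm be removed while only one arm is present. The forward step should prefer the C7 triflate on the trisubstituted alkene; a regioisomeric mono-coupled product would do no harm, because it converges on 26.

24 to 20 and 21 (through 22 and 23). The bond Cb–CH2 and the carbon–metal bond at Ca are cut. Adding the side chain and the metal across the double bond of 20 creates Ca and Cb together, cis by the syn course of the addition, and leaves the metal where the coupling needs it. The arm is reduced to an achiral C5 ring and a C6 bromide. The forward step must tell the two enantiotopic faces at each olefinic carbon of 20 apart.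

20 to 17 to 16. The ring bond between the carbene carbon and the CMe2 carbon is cut. 20 is volatile and not stored, so it is made when needed from 16 through 17. The only demand is that 20 leaves the hot zone as it forms.

15 to 12. The two O–S bonds are cut and the C4 methyl group is traced back to a methylidene. In the syn cage a hydrogen on C4 next to the C3 carbonyl must point into the cleft toward C7, because a methyl group there would not fit. A 4-methyl-3-ketone could therefore not be enolised by an external base. The C3=C4 enolate is instead generated by adding hydride to the outward CH2, and the C7 enolate by ordinary deprotonation at C8. The demand is the order of events: C7 must be an enolate before the hydride arrives.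

12 to 9. The bond C1–C2 is cut (key step). It joins the α-carbon of one ketone to the β-carbon of the other in a 1,5-diketone. Its cleavage opens the central six-membered ring, turns the cage into two monocycles joined by C5–C6, and removes two stereocentres. In 9 the ring B ketone has α-hydrogens only at C2, because C4 is sp2. This prepares step 6 and excludes both the competing closure from C4 to C1 (a bicyclo[2.2.1]heptanone) and retro-Michael loss of ring A. The forward step needs a boat-like, stacked transition state and the like configuration at C5/C6.

9 to 6. The exocyclic carbon on C4 is removed. It is added to an enol ether whose regiochemistry (C3=C4) follows directly from the conjugate addition that made C5–C6, so no regioselective enolisation is needed. The forward step must avoid migration of the new double bond into the ring.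

6 to 4. The C8=C1 double bond is taken back to the saturated ketone. The union step must use a donor that is not a diene: a silyl dienol ether of an already unsaturated ring A would be a cyclic 1,3-diene, would add to the enone as a Diels–Alder diene and would close C1–C4. Dehydrogenation at this stage is unambiguous, because the ring A ketone can enolise only toward C8 and the ring B oxygen is still masked.

4 to 2 and 3. The bond C5–C6 is cut, between the α-carbon of ring A and the β-carbon of ring B. This divides the core into two commercial five-membered rings. The forward step must create the quaternary centre, control the face of 3 (C5) and the relative orientation of the partners (C6), and hand over the silyl group so that ring B stays masked.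

2 to 1. The O–Si bond is cut. The forward step needs the more substituted enol ether.

## Other disconnections considered

Alternative 1: The cut runs through the arm cyclopropane (Ca–Cb and Ca–CMe2). An engineered haem protein would transfer the carbene carbon of ethyl diazoacetate A3 to the trisubstituted alkene of 6-methylhept-5-en-2-one A2 and give the cis ester A1, with both arm stereocentres and the free ketone, in one step.
- In its favour: two cheap achiral liquids, no protecting group, water as solvent, and no volatile cyclopropene. On raw-material cost and handling of the arm precursor it would be the better plan. In arm stereocentres set per step it is the equal of the carbometalation in step 9.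
- Against it here: unactivated trisubstituted aliphatic alkenes are poor acceptors for haem carbenes, and cis selectivity runs against the intrinsic trans preference and would have to be evolved. More seriously, the carbene carbon arrives with an ester carbon that the target does not contain, since Ca is bonded directly to C3 or C7. Excising that carbon means decarboxylative halogenation or coupling through a cyclopropyl radical, which inverts rapidly and would be expected to drain cis toward trans. The free ketone would also have to be masked before any organometallic is made.
- Comparison: structurally the alternative builds the arm ring from an acyclic ketone and leaves the core untouched, so it competes only with steps 7–9. Mechanistically it sets Ca as a carbene-derived centre, whereas the chosen plan creates Ca as the carbon–metal bond that the coupling needs. In step count, one enzymatic step plus at least three further operations stand against the single step 9.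

Alternative 2: The cut removes ring B through C2–C3 and C4–C5. Monovalent cobalt, generated from CoI2(Ph2PCH2CH2PPh2) with Zn and ZnI2, would join the triene termini of the arm-bearing methylcycloheptatriene A5 to the alkyne A6 in a [6+2] cycloaddition and give the bicyclo[4.2.1]nonatriene A4.
- In its favour: ring B, the cis relation of C2 and C5, the C3=C4 alkene with its methyl group and both arms arrive in one convergent step. Neither the enol triflates nor the two couplings at hindered alkenyl carbons (steps 6, 10 and 11) would be needed. On convergence and on avoiding late work on the concave cage this plan would be the better one.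
- Against it: A4 still lacks C9. It must be added across C1 and C6 of the remaining diene, forming quaternary C6 with the facial sense that gives the syn cage; this is a formal [4+1] addition for which only an indirect cyclopropanation–rearrangement sequence can be defended. A5 equilibrates by 1,5-hydrogen shifts and through its norcaradiene, so a single positional isomer is hard to hold. The unsymmetrical alkyne can add in two orientations. The only stereocontrol for C2 and C5 is the remote arm, so a diastereomer mixture is to be expected.
- Comparison: structurally the alternative postpones exactly what the chosen plan settles first (quaternary C6 and the syn relation, fixed in steps 2 and 5 by a covalent tether). Mechanistically it relies on metal-templated cycloaddition where the chosen plan uses polar enolate chemistry with a ring-enforced transition state. The [6+2] step itself is shorter, but making A5 and inserting C9 would probably cost more steps than steps 1–6.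

Alternative 3: The cut is the same as in the chosen plan (Ca–C7 and Ca–C3) with reversed roles. Pd(OAc)2 (divalent palladium), directed by the quinolin-8-yl amide group of A9, would activate the ring methylene C–H cis to the amide and couple it twice with the core bis(alkenyl iodide) A8 to give A7.
- In its favour: A9 is accessible in enantiopure form from the chiral pool, the cis relation follows from the palladacycle, and no organometallic or volatile cyclopropene is handled. On security of the arm stereochemistry it is the equal of step 9 and arguably the better, because the configuration is bought, not induced.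
- Against it: directed cyclopropane C–H coupling is established with aryl iodides, much less with alkenyl iodides. Here both partners are hindered (one alkenyl iodide is tetrasubstituted, the other flanks quaternary C6) and the coupling must occur twice. A8 would itself have to be derived from 15 or a close relative, so every step up to step 6 is still needed. After the coupling each amide carbon must become a 3-oxobutyl chain: removal of the robust auxiliary, reduction and a three-carbon homologation on both arms beside the stacked diene, through an aldehyde oxidation level prone to epimerisation.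
- Comparison: on structure the two plans make the same bonds. On mechanism the alternative replaces transmetalation of a configurationally stable cyclopropylmetal by concerted metalation–deprotonation. On step economy it is clearly longer after the coupling (at least four extra operations against one deprotection).

Key step: step 5

Remark on the chemistry: atom labels C1–C10 of the tricyclic core are used for the corresponding atoms of all earlier intermediates. Ca is the arm carbon bonded to the core and Cb the arm carbon bearing the side chain. 2-Methylcyclopentanone is used as the racemate because its stereocentre is erased in step 1. Where a CIP descriptor of the core differs between intermediates (C5 in 25), only substituent priorities have changed; the spatial arrangement is that of 27 throughout.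

## Route

Step 1
Reactants: 1 2-methylcyclopentan-1-one (racemic)
Product: 2 triethyl[(2-methylcyclopent-1-en-1-yl)oxy]silane
Conditions: Et3SiCl, NaI, Et3N, MeCN, 25 → 50 °C; distillation
Reagents that add atoms: chlorotriethylsilane, CC[Si](Cl)(CC)CC
Why: Iodosilane formed in situ silylates reversibly, so the more substituted (thermodynamic) silyl enol ether should predominate; the stereocentre of 1 is erased here. The minor trisubstituted isomer is removed by distillation.

Step 2
Reactants: 2 triethyl[(2-methylcyclopent-1-en-1-yl)oxy]silane; 3 cyclopent-2-en-1-one
Product: 4 (2S)-2-methyl-2-[(1S)-3-(triethylsilyloxy)cyclopent-2-en-1-yl]cyclopentan-1-one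
Conditions: (S)-1-(2-methylphenyl)-3,3-diphenyltetrahydro-1H,3H-pyrrolo[1,2-c][1,3,2]oxazaborole·HNTf2 (20 mol %), Ph3PO (25 mol %), toluene, −40 → −20 °C; Et3N quench, filtration through Et3N-deactivated silica
Reagents that add atoms: none
Why: Mukaiyama–Michael addition: the cationic oxazaborole binds the carbonyl of 3 and shields one face, so C6 of 2 should attack the exposed face of the β-carbon (C5 becomes S), and the silyl group passes to the new enolate oxygen, which fixes the ring B enol ether toward C4. An open transition state with the two π systems anti and ring B turned away from ring A should favour the like (S,S) pairing at the new quaternary C6 only moderately; the C6 epimer is removed by chromatography at 9 or, at the latest, as the anti cage after step 5. A donor without a diene unit is chosen because a silyloxy-substituted cyclopentadiene would add to 3 as a Diels–Alder diene and close the unwanted C1–C4 bond.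

Step 3
Reactants: 4 (2S)-2-methyl-2-[(1S)-3-(triethylsilyloxy)cyclopent-2-en-1-yl]cyclopentan-1-one
Product: 6 (5S)-5-methyl-5-[(1S)-3-(triethylsilyloxy)cyclopent-2-en-1-yl]cyclopent-2-en-1-one, via lithium enolate 5 (not isolated)
Conditions: LiN(iPr)2, THF, −78 °C; then PhS(Cl)=N-t-Bu, −78 °C
Reagents that add atoms: none
Why: Enolate 5 can form only toward C8, because C6 is quaternary and the ring B oxygen is locked as its enol ether; attack on the sulfinimidoyl chloride and syn-elimination of the sulfenamide give the enone at low temperature (one-pot ketone dehydrogenation through enolate sulfinimidoylation). No stereocentre is touched.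

Step 4
Reactants: 6 (5S)-5-methyl-5-[(1S)-3-(triethylsilyloxy)cyclopent-2-en-1-yl]cyclopent-2-en-1-one
Product: 9 (5S)-5-methyl-5-[(1S)-2-methylidene-3-oxocyclopentyl]cyclopent-2-en-1-one, via Mannich base 7 (not isolated), via ammonium iodide 8 (not isolated)
Conditions: Me2N=CH2+ I−, CH2Cl2, 0 → 25 °C; then MeI, 25 °C; then aq NaHCO3, 25 °C; used without storage
Reagents that add atoms: dimethylmethylideneammonium iodide, C=[N+](C)C.[I-]
Why: The enol ether attacks the iminium ion at C4 (Mannich reaction); N-methylation and Hofmann-type β-elimination then give the α-methylidene ketone, with regiochemistry fixed in step 2. Mild bicarbonate should avoid migration of the new double bond into the ring, which would erase C5.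

Step 5
Reactants: 9 (5S)-5-methyl-5-[(1S)-2-methylidene-3-oxocyclopentyl]cyclopent-2-en-1-one
Product: 12 (1S,2S,5S,6S)-6-methyl-4-methylidene-syn-tricyclo[4.2.1.1(2,5)]decane-3,7-dione, via lithium dienolate 10 (not isolated), via lithium enolate 11 (not isolated)
Conditions: LiN(SiMe3)2, THF (0.01 M), −78 → −20 °C; AcOH, −78 °C
Reagents that add atoms: none
Why: LiN(SiMe3)2 removes a C2 hydrogen of 9, the only α-hydrogen of the ring B ketone, and gives the cross-conjugated dienolate 10. Enolate 10 adds through C2 to C1, the β-carbon of the ring A enone, and the resulting C7 enolate 11 is protonated at C8 by acetic acid. The closest known reaction type is the intramolecular Michael addition of a kinetic ketone enolate to a cyclopentenone that closes a bridged six-membered ring. The ring formed is C1–C2–C10–C5–C6–C9, closed in the 6-exo-trig mode (C8 stays outside the new ring). The new stereocentres C1 and C2 are controlled by the existing C5–C6 bond: the new bond can only form cis to it on both five-membered rings, and with the like (5S,6S) pairing this means the stacked, boat-like transition state that gives the syn cage (1S,2S). The selectivity needed is enolisation at C2 alone, and the substrate secures it, since C4 is sp2 and C6 is quaternary; closure from C4 to C1 and retro-Michael loss of ring A are therefore excluded, and γ-deprotonation at C9 is unproductive and reversible. A second Michael addition of 11 through C8 to the methylidene carbon would require a C3=C4 enolate that is trans within a six-membered ring, and addition of C2 to the C7 carbonyl would give a strained bicyclo[2.2.1]heptanolate that should revert. High dilution suppresses intermolecular addition to the methylidene ketone.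

Step 6
Reactants: 12 (1S,2S,5S,6S)-6-methyl-4-methylidene-syn-tricyclo[4.2.1.1(2,5)]decane-3,7-dione
Product: 15 (1S,2S,5S,6S)-4,6-dimethyl-syn-tricyclo[4.2.1.1(2,5)]deca-3,7-diene-3,7-diyl bis(trifluoromethanesulfonate), via potassium enolate 13 (not isolated), via bis-enolate 14 (not isolated)
Conditions: KN(SiMe3)2, THF, −78 °C; LiBH(s-Bu)3, −78 °C; PhNTf2, −78 → 0 °C; H2O
Reagents that add atoms: N-phenylbis(trifluoromethanesulfonimide), O=S(=O)(N(c1ccccc1)S(=O)(=O)C(F)(F)F)C(F)(F)F
Why: C7 can enolise only toward C8 (C6 quaternary, outward C8–H) and the ring B ketone has no removable α-hydrogen (C2 is a bridgehead, C4 is sp2), so KN(SiMe3)2 gives 13, which also protects C7 from hydride. LiBH(s-Bu)3 then adds hydride to the outward CH2 of the enone (conjugate reduction) and creates the C3=C4 enolate with its methyl group, without any proton having to leave the concave face. O-Sulfonylation of both enolates gives the bis(enol triflate).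

Step 7
Reactants: 16 3-methylbut-2-enal
Product: 17 4-methyl-N′-[(E)-3-methylbut-2-en-1-ylidene]benzenesulfonohydrazide
Conditions: TsNHNH2, MeOH, 25 °C
Reagents that add atoms: 4-methylbenzenesulfonohydrazide, NNS(=O)(=O)c1ccc(C)cc1
Why: Condensation of the aldehyde with the sulfonyl hydrazide (hydrazone formation).

Step 8
Reactants: 17 4-methyl-N′-[(E)-3-methylbut-2-en-1-ylidene]benzenesulfonohydrazide
Product: 20 3,3-dimethylcyclopropene, via sodium salt 18 (not isolated), via diazoalkene 19 (not isolated)
Conditions: NaOMe, MeOH, then solvent removed; diglyme, 150 °C, N2 stream into a −78 °C trap (THF)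
Reagents that add atoms: none
Why: Bamford–Stevens reaction: the sodium salt loses sulfinate to give 19, which loses N2, and the vinylcarbene closes to the cyclopropene. The product cannot isomerise further because C3 bears no hydrogen, and it is swept out of the hot flask as it forms.

Step 9
Reactants: 20 3,3-dimethylcyclopropene; 21 2-(2-bromoethyl)-2-methyl-1,3-dioxolane
Product: 24 {(1R,3R)-2,2-dimethyl-3-[2-(2-methyl-1,3-dioxolan-2-yl)ethyl]cyclopropyl}zinc chloride (cis; titrated THF solution kept under argon at −20 °C), via alkylmagnesium bromide 22 (not isolated), via cyclopropylmagnesium bromide 23 (not isolated)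
Conditions: 21, Mg, THF, ≤ 30 °C; 20 (1.2 equiv), CuBr·SMe2 (3 mol %), Josiphos ligand 1-[2-(diphenylphosphino)ferrocenyl]ethyldi-tert-butylphosphine (3.3 mol %, antipode giving (1R,3R)-23), THF/Et2O, −10 °C; ZnCl2 (1.05 equiv), THF, 0 °C
Reagents that add atoms: zinc chloride, Cl[Zn]Cl
Why: Copper-catalysed syn-carbomagnesiation of the cyclopropene places the alkyl chain and magnesium cis, and the chiral diphosphine should select one of the two enantiotopic faces at either olefinic carbon, which sets Ca and Cb together. The slight excess of 20 ensures that no primary alkylmetal survives, and transmetalation to zinc proceeds with retention to a cyclopropylzinc that is configurationally stable and can be stored as a stock solution for steps 10 and 11.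

Step 10
Reactants: 15 (1S,2S,5S,6S)-4,6-dimethyl-syn-tricyclo[4.2.1.1(2,5)]deca-3,7-diene-3,7-diyl bis(trifluoromethanesulfonate); 24 {(1R,3R)-2,2-dimethyl-3-[2-(2-methyl-1,3-dioxolan-2-yl)ethyl]cyclopropyl}zinc chloride
Product: 25 (1S,2S,5R,6S)-7-{(1R,3S)-2,2-dimethyl-3-[2-(2-methyl-1,3-dioxolan-2-yl)ethyl]cyclopropyl}-4,6-dimethyl-syn-tricyclo[4.2.1.1(2,5)]deca-3,7-dien-3-yl trifluoromethanesulfonate
Conditions: 24 (1.15 equiv), Pd(OAc)2 (3 mol %), 2-dicyclohexylphosphino-2′,6′-dimethoxybiphenyl (6 mol %), THF, 25 °C
Reagents that add atoms: none
Why: Negishi coupling: zerovalent palladium should insert first into the C7 triflate, which sits on the trisubstituted alkene with only hydrogen on C8, and transmetalation and reductive elimination proceed with retention at the cyclopropyl carbon. Any C3-coupled regioisomer formed alongside converges on 26 in step 11 and need not be removed. The diastereomer that arises from the minor enantiomer of 24 is separated here by chromatography, while only one arm is present.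

Step 11
Reactants: 25 (1S,2S,5R,6S)-7-{(1R,3S)-2,2-dimethyl-3-[2-(2-methyl-1,3-dioxolan-2-yl)ethyl]cyclopropyl}-4,6-dimethyl-syn-tricyclo[4.2.1.1(2,5)]deca-3,7-dien-3-yl trifluoromethanesulfonate; 24 {(1R,3R)-2,2-dimethyl-3-[2-(2-methyl-1,3-dioxolan-2-yl)ethyl]cyclopropyl}zinc chloride
Product: 26 (1S,2S,5S,6S)-4,6-dimethyl-3,7-bis{(1R,3S)-2,2-dimethyl-3-[2-(2-methyl-1,3-dioxolan-2-yl)ethyl]cyclopropyl}-syn-tricyclo[4.2.1.1(2,5)]deca-3,7-diene
Conditions: 24 (2.0 equiv), Pd(OAc)2 (8 mol %), 2-dicyclohexylphosphino-2′,6′-dimethoxybiphenyl (16 mol %), THF, 60 °C
Reagents that add atoms: none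
Why: Second stereoretentive Negishi coupling, now at the tetrasubstituted C3 enol triflate; more catalyst, a larger excess of the zinc reagent and a higher temperature are acceptable because 25 holds no other electrophilic site. Retention at the cyclopropyl carbon places the second cis arm and completes the carbon skeleton with all eight stereocentres.

Step 12
Reactants: 26 (1S,2S,5S,6S)-4,6-dimethyl-3,7-bis{(1R,3S)-2,2-dimethyl-3-[2-(2-methyl-1,3-dioxolan-2-yl)ethyl]cyclopropyl}-syn-tricyclo[4.2.1.1(2,5)]deca-3,7-diene
Product: 27 (1S,2S,5S,6S)-4,6-dimethyl-3,7-bis[(1R,3S)-2,2-dimethyl-3-(3-oxobutyl)cyclopropyl]-syn-tricyclo[4.2.1.1(2,5)]deca-3,7-diene (CNP0300925.1)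
Conditions: pyridinium p-toluenesulfonate, acetone/H2O, 40 °C, exclusion of light
Reagents that add atoms: water, O
Why: Acid-catalysed ketal hydrolysis; the weak pyridinium acid is chosen to spare the vinylcyclopropanes and the stacked diene. No stereocentre is affected.

## Compound list

1 | 2-methylcyclopentan-1-one (racemic) | CC1CCCC1=O | starting material
2 | triethyl[(2-methylcyclopent-1-en-1-yl)oxy]silane | CC1=C(O[Si](CC)(CC)CC)CCC1 | intermediate
3 | cyclopent-2-en-1-one | O=C1C=CCC1 | starting material
4 | (2S)-2-methyl-2-[(1S)-3-(triethylsilyloxy)cyclopent-2-en-1-yl]cyclopentan-1-one | O=C1CCC[C@@]1(C)[C@H]1CCC(O[Si](CC)(CC)CC)=C1 | intermediate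
5 | lithium enolate of 4 (C7–O–Li, C7=C8) | [Li]OC1=CCC[C@@]1(C)[C@H]1CCC(O[Si](CC)(CC)CC)=C1 | intermediate
6 | (5S)-5-methyl-5-[(1S)-3-(triethylsilyloxy)cyclopent-2-en-1-yl]cyclopent-2-en-1-one | O=C1C=CC[C@@]1(C)[C@H]1CCC(O[Si](CC)(CC)CC)=C1 | intermediate
7 | (5S)-5-{(1S)-2-[(dimethylamino)methyl]-3-oxocyclopentyl}-5-methylcyclopent-2-en-1-one (both C4 epimers) | O=C1C=CC[C@@]1(C)[C@H]1CCC(=O)C1CN(C)C | intermediate
8 | N,N,N-trimethyl-1-{(2S)-2-[(1S)-1-methyl-2-oxocyclopent-3-en-1-yl]-5-oxocyclopentyl}methanaminium iodide (both C4 epimers) | O=C1C=CC[C@@]1(C)[C@H]1CCC(=O)C1C[N+](C)(C)C.[I-] | intermediate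
9 | (5S)-5-methyl-5-[(1S)-2-methylidene-3-oxocyclopentyl]cyclopent-2-en-1-one | O=C1C=CC[C@@]1(C)[C@H]1CCC(=O)C1=C | intermediate
10 | lithium (4S)-5-methylidene-4-[(1S)-1-methyl-2-oxocyclopent-3-en-1-yl]cyclopent-1-en-1-olate (C2 enolate of 9) | O=C1C=CC[C@@]1(C)[C@H]1CC=C(O[Li])C1=C | intermediate
11 | lithium C7 enolate (C7=C8) of 12, stereocentres as in 12 | [Li]OC1=C[C@@H]2C[C@@]1(C)[C@H]1C[C@@H]2C(=O)C1=C | intermediate
12 | (1S,2S,5S,6S)-6-methyl-4-methylidene-syn-tricyclo[4.2.1.1(2,5)]decane-3,7-dione | O=C1C[C@@H]2C[C@@]1(C)[C@H]1C[C@@H]2C(=O)C1=C | intermediate
13 | potassium C7 enolate (C7=C8) of 12, stereocentres as in 12 | [K]OC1=C[C@@H]2C[C@@]1(C)[C@H]1C[C@@H]2C(=O)C1=C | intermediate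
14 | potassium lithium (1S,2S,5S,6S)-4,6-dimethyl-syn-tricyclo[4.2.1.1(2,5)]deca-3,7-diene-3,7-bis(olate) | [K]OC1=C[C@@H]2C[C@@]1(C)[C@H]1C[C@@H]2C(O[Li])=C1C | intermediate
15 | (1S,2S,5S,6S)-4,6-dimethyl-syn-tricyclo[4.2.1.1(2,5)]deca-3,7-diene-3,7-diyl bis(trifluoromethanesulfonate) | FC(F)(F)S(=O)(=O)OC1=C[C@@H]2C[C@@]1(C)[C@H]1C[C@@H]2C(OS(=O)(=O)C(F)(F)F)=C1C | intermediate
16 | 3-methylbut-2-enal | CC(C)=CC=O | starting material
17 | 4-methyl-N′-[(E)-3-methylbut-2-en-1-ylidene]benzenesulfonohydrazide | CC(C)=C/C=N/NS(=O)(=O)c1ccc(C)cc1 | intermediate
18 | sodium salt of 17 (N-deprotonated) | CC(C)=C/C=N/[N-]S(=O)(=O)c1ccc(C)cc1.[Na+] | intermediate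
19 | 1-diazo-3-methylbut-2-ene | CC(C)=CC=[N+]=[N-] | intermediate
20 | 3,3-dimethylcyclopropene | CC1(C)C=C1 | intermediate
21 | 2-(2-bromoethyl)-2-methyl-1,3-dioxolane | CC1(CCBr)OCCO1 | starting material
22 | [2-(2-methyl-1,3-dioxolan-2-yl)ethyl]magnesium bromide | CC1(CC[Mg]Br)OCCO1 | intermediate
23 | {(1R,3R)-2,2-dimethyl-3-[2-(2-methyl-1,3-dioxolan-2-yl)ethyl]cyclopropyl}magnesium bromide (cis) | CC1(CC[C@H]2[C@@H]([Mg]Br)C2(C)C)OCCO1 | intermediate
24 | {(1R,3R)-2,2-dimethyl-3-[2-(2-methyl-1,3-dioxolan-2-yl)ethyl]cyclopropyl}zinc chloride (cis) | CC1(CC[C@H]2[C@@H]([Zn]Cl)C2(C)C)OCCO1 | intermediate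
25 | (1S,2S,5R,6S)-7-{(1R,3S)-2,2-dimethyl-3-[2-(2-methyl-1,3-dioxolan-2-yl)ethyl]cyclopropyl}-4,6-dimethyl-syn-tricyclo[4.2.1.1(2,5)]deca-3,7-dien-3-yl trifluoromethanesulfonate | CC5(OCCO5)CC[C@H]1[C@@H](C2=C[C@@H]3C[C@@]2(C)[C@H]2C[C@@H]3C(OS(=O)(=O)C(F)(F)F)=C2C)C1(C)C | intermediate
26 | (1S,2S,5S,6S)-4,6-dimethyl-3,7-bis{(1R,3S)-2,2-dimethyl-3-[2-(2-methyl-1,3-dioxolan-2-yl)ethyl]cyclopropyl}-syn-tricyclo[4.2.1.1(2,5)]deca-3,7-diene | CC5(OCCO5)CC[C@H]1[C@@H](C2=C[C@@H]3C[C@@]2(C)[C@H]2C[C@@H]3C([C@@H]3[C@H](CCC6(C)OCCO6)C3(C)C)=C2C)C1(C)C | intermediate
27 | (1S,2S,5S,6S)-4,6-dimethyl-3,7-bis[(1R,3S)-2,2-dimethyl-3-(3-oxobutyl)cyclopropyl]-syn-tricyclo[4.2.1.1(2,5)]deca-3,7-diene | CC(=O)CC[C@H]1[C@@H](C2=C[C@@H]3C[C@@]2(C)[C@H]2C[C@@H]3C([C@@H]3[C@H](CCC(C)=O)C3(C)C)=C2C)C1(C)C | target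

## Step count and least certain steps

Total: 12 steps. Longest linear sequence: 9 steps (steps 1–6, 10, 11, 12); steps 7–9 form the side branch that supplies the arm reagent.

Step 5 (key step). The regiochemistry of ring closure is secured by the substrate, so the likely failures are competing courses of the anions: addition of the amide base or of 10 or 11 to the methylidene ketone of a second molecule (oligomerisation), vinylogous deprotonation at C5 through the methylidene group with loss of that stereocentre, or closure so slow through the strained boat-like transition state that 10 is merely reprotonated. Material with the unlike C5/C6 pairing would close to the anti cage and must be removed here if not before. Fallback, from 9 back to 12: 9 is converted with Me3SiOTf and Et3N into the 2-(trimethylsilyloxy)diene F1 (only the C2=C3 enol ether is possible). F1 is cyclised with catalytic HNTf2 in CH2Cl2 at −78 °C in an intramolecular Mukaiyama–Michael addition to the tricyclic 7-silyl enol ether F2, and mild aqueous acid returns 12. This replaces the basic enolate by a neutral nucleophile and removes the anionic side reactions.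

Step 2. Three processes can go wrong: slow turnover because the tetrasubstituted enol ether is a weaker nucleophile than the ketene acetals usually used with this catalyst, achiral silyl-cation catalysis that erodes facial selectivity, and weak discrimination between the like and unlike approach at C6. If the sense of induction at C5 proves opposite, the (R)-oxazaborole is used. Fallback, from 1 back to 9, with an auxiliary on the acceptor: 1 is deprotonated on its unsubstituted side (LiN(iPr)2, −78 °C) and dehydrogenated with PhS(Cl)=N-t-Bu to 5-methylcyclopent-2-en-1-one F3. F3 is deprotonated at C5 (LiN(iPr)2, −78 °C) and added to the ZnBr2 chelate of the auxiliary-bearing acceptor (R)-2-[(4-methylphenyl)sulfinyl]cyclopent-2-en-1-one F4, whose aryl group blocks one face of the β-carbon. MeI in the same flask then gives the α-methyl-α-sulfinyl ketone F5, with the methyl group trans to the ring A substituent. Thermolysis (toluene, 110 °C, CaCO3) eliminates the sulfenic acid toward the methyl group, the only position with a syn hydrogen, and gives 9. Ring A is already unsaturated in this variant, which is tolerable because the donor is a lithium dienolate and not a silyloxydiene under Lewis acid.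

Step 6. Incomplete enolisation of C7 would allow 1,2-reduction of that ketone; enolate 13 could add to unreacted methylidene ketone; and O-sulfonylation of the tetrasubstituted C3 enolate could be sluggish. Fallback, from 12 back to 15, in separate operations: chemoselective conjugate reduction with [(Ph3P)CuH]6 and Me3SiCl (THF, −40 °C) leaves the C7 ketone untouched and gives the 3-silyl enol ether F6. KN(SiMe3)2 and PhNTf2 then convert C7 into its enol triflate F7, and CsF with PhNTf2 in 1,2-dimethoxyethane exchanges the silyl group for triflate and gives 15.

Step 9. The enantiotopic discrimination on the symmetric cyclopropene may be incomplete, the ketal-bearing Grignard reagent 22 may decompose before it adds, and the cyclopropylzinc may be partly protonated on storage, so that its titre and purity drift between steps 10 and 11. Fallback, from 23 back to 25 (and again to 26 in step 11): 23 is quenched with 2-isopropoxy-4,4,5,5-tetramethyl-1,3,2-dioxaborolane to give the cyclopropylboronic pinacol ester F8, which is isolated, freed from protonated arm and, if necessary, brought to enantiopurity by preparative chromatography on a chiral stationary phase. F8 then replaces 24 in Suzuki–Miyaura couplings with 15 and with 25 (Pd(OAc)2, 2-dicyclohexylphosphino-2′,6′-diisopropoxybiphenyl, K3PO4, toluene/H2O, 90 °C), again with retention at Ca.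

Step 11. Transmetalation of the bulky secondary cyclopropylzinc onto the alkenylpalladium at tetrasubstituted C3 may be too slow, so that the triflate is reduced or hydrolysed instead of coupled. Fallback, from 25 back to 26, with the roles of the partners exchanged: 25 is borylated (bis(pinacolato)diboron, PdCl2(PPh3)2, KOPh, toluene, 50 °C) to the alkenylboronic pinacol ester F9. A portion of 23 is quenched with I2 at −78 °C, with retention, to the cis-cyclopropyl iodide F10. F9 and F10 are then joined in a Suzuki–Miyaura coupling of an iodocyclopropane (Pd(OAc)2, PPh3, K2CO3, Bu4NCl, DMF/H2O, 90 °C), in which oxidative addition at the cyclopropyl carbon also proceeds with retention, to give 26.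

## Further compounds

F1 | step 5 | (5S)-5-methyl-5-[(1S)-2-methylidene-3-(trimethylsilyloxy)cyclopent-3-en-1-yl]cyclopent-2-en-1-one | O=C1C=CC[C@@]1(C)[C@H]1CC=C(O[Si](C)(C)C)C1=C
F2 | step 5 | (1S,2S,5R,6S)-6-methyl-4-methylidene-7-(trimethylsilyloxy)-syn-tricyclo[4.2.1.1(2,5)]dec-7-en-3-one (spatial arrangement as in 12) | C[Si](C)(C)OC1=C[C@@H]2C[C@@]1(C)[C@H]1C[C@@H]2C(=O)C1=C
F3 | step 2 | 5-methylcyclopent-2-en-1-one (racemic) | CC1CC=CC1=O
F4 | step 2 | (R)-2-[(4-methylphenyl)sulfinyl]cyclopent-2-en-1-one | Cc1ccc(cc1)[S@@](=O)C1=CCCC1=O
F5 | step 2 | (5S)-5-methyl-5-{(1R,2S)-2-methyl-2-[(R)-(4-methylphenyl)sulfinyl]-3-oxocyclopentyl}cyclopent-2-en-1-one (C5 and C6 arranged as in 9, C4 methyl trans to ring A) | O=C1C=CC[C@@]1(C)[C@H]1CCC(=O)[C@@]1(C)[S@](=O)c1ccc(C)cc1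
F6 | step 6 | (1S,2S,5S,6S)-4,6-dimethyl-3-(trimethylsilyloxy)-syn-tricyclo[4.2.1.1(2,5)]dec-3-en-7-one | O=C1C[C@@H]2C[C@@]1(C)[C@H]1C[C@@H]2C(O[Si](C)(C)C)=C1C
F7 | step 6 | (1S,2S,5S,6S)-4,6-dimethyl-3-(trimethylsilyloxy)-syn-tricyclo[4.2.1.1(2,5)]deca-3,7-dien-7-yl trifluoromethanesulfonate | FC(F)(F)S(=O)(=O)OC1=C[C@@H]2C[C@@]1(C)[C@H]1C[C@@H]2C(O[Si](C)(C)C)=C1C
F8 | step 9 | 2-{(1R,3S)-2,2-dimethyl-3-[2-(2-methyl-1,3-dioxolan-2-yl)ethyl]cyclopropyl}-4,4,5,5-tetramethyl-1,3,2-dioxaborolane (cis) | CC1(CC[C@H]2[C@@H](B3OC(C)(C)C(C)(C)O3)C2(C)C)OCCO1
F9 | step 11 | alkenylboronic pinacol ester corresponding to 25: 4,4,5,5-tetramethyl-1,3,2-dioxaborolan-2-yl in place of the triflate at C3, all stereocentres arranged as in 25 | CC5(OCCO5)CC[C@H]1[C@@H](C2=C[C@@H]3C[C@@]2(C)[C@H]2C[C@@H]3C(B4OC(C)(C)C(C)(C)O4)=C2C)C1(C)C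
F10 | step 11 | 2-{2-[(1R,3R)-3-iodo-2,2-dimethylcyclopropyl]ethyl}-2-methyl-1,3-dioxolane (cis) | CC1(CC[C@H]2[C@@H](I)C2(C)C)OCCO1
A1 | alternative 1 | ethyl (1R,3S)-2,2-dimethyl-3-(3-oxobutyl)cyclopropane-1-carboxylate | CC(=O)CC[C@H]1[C@@H](C(=O)OCC)C1(C)C
A2 | alternative 1 | 6-methylhept-5-en-2-one | CC(=O)CCC=C(C)C
A3 | alternative 1 | ethyl diazoacetate | CCOC(=O)C=[N+]=[N-]
A4 | alternative 2 | bicyclo[4.2.1]nona-2,4,7-triene carrying both ketal-protected arms (C9 absent) | CC1=C([C@@H]2[C@H](CCC3(C)OCCO3)C2(C)C)C=C[C@@H]4C[C@H]1C(C)=C4[C@@H]5[C@H](CCC6(C)OCCO6)C5(C)C
A5 | alternative 2 | 1-methyl-2-(ketal-protected arm)cyclohepta-1,3,5-triene | CC1=CCC=CC=C1[C@@H]2[C@H](CCC3(C)OCCO3)C2(C)C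
A6 | alternative 2 | 2-{2-[(1S,3R)-2,2-dimethyl-3-(prop-1-yn-1-yl)cyclopropyl]ethyl}-2-methyl-1,3-dioxolane (cis) | CC#C[C@@H]1[C@H](CCC2(C)OCCO2)C1(C)C
A7 | alternative 3 | core bearing two cis-cyclopropyl N-(quinolin-8-yl)amides at C3 and C7 | O=C(Nc1cccc2cccnc12)[C@H]1[C@@H](C2=C[C@@H]3C[C@@]2(C)[C@H]2C[C@@H]3C([C@@H]3[C@H](C(=O)Nc4cccc5cccnc45)C3(C)C)=C2C)C1(C)C
A8 | alternative 3 | (1S,2S,5S,6S)-3,7-diiodo-4,6-dimethyl-syn-tricyclo[4.2.1.1(2,5)]deca-3,7-diene | IC1=C[C@@H]2C[C@@]1(C)[C@H]1C[C@@H]2C(I)=C1C
A9 | alternative 3 | (1S)-2,2-dimethyl-N-(quinolin-8-yl)cyclopropane-1-carboxamide | O=C(Nc1cccc2cccnc12)[C@H]1CC1(C)C
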